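**Plan**
1. Retrosynthetic cuts: first the three O-benzyl groups that mask the ring A hydroxyls (ring A = the 2,3,4-trihydroxy-6-methylbenzoyl ring). Then both bonds at the depside carbonyl carbon at once, ring A C-1–C(=O) and C(=O)–O-4 of ring B (ring B = the methyl 2-hydroxy-3,6-dimethylbenzoate ring). This leaves an aryl iodide, CO and a phenol; the C–I and O–Bn bonds then lead back to 5-methylpyrogallol.
2. Enabling feature: the depside C=O is a single carbon held between an sp2 carbon of ring A and O-4 of ring B, so it can come from carbon monoxide. Ring A derives from symmetric 5-methylpyrogallol, whose two free CH positions (C-4/C-6) are equivalent, so iodine can enter only at the required carbon. In ring B, O-2–H is hydrogen-bonded to the C-1 ester carbonyl, so only O-4–H is free to react.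
3. Forward order: both benzene rings are bought and no ring is built. The sequence is benzylation, iodination, three-component carbonylative coupling of the two arenes through CO, then global hydrogenolysis.
4. Stereochemistry: the target has no stereocentre, stereogenic axis or stereogenic double bond, so nothing has to be controlled.

Key step: step 3

Remark on the chemistry: the target SMILES carries no stereodescriptor and the structure holds no stereogenic element, so "single enantiomer" is taken to mean the achiral compound itself.

**Step 1**
Reactants: 1 5-methylpyrogallol (5-methylbenzene-1,2,3-triol)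
Product: 2 1,2,3-tris(benzyloxy)-5-methylbenzene
Conditions: BnBr (3.6 equiv), K2CO3 (4 equiv), degassed DMF, Ar, 60 °C
Reagents that add atoms: benzyl bromide, BrCc1ccccc1
Why: Threefold Williamson ether synthesis of phenoxides with a primary benzylic bromide is routine for pyrogallols, and exclusion of air prevents oxidation of the electron-rich triphenolate.

**Step 2**
Reactants: 2 1,2,3-tris(benzyloxy)-5-methylbenzene
Product: 3 1,2,3-tris(benzyloxy)-4-iodo-5-methylbenzene
Conditions: NIS (1.05 equiv), TFA (0.1 equiv), MeCN/CH2Cl2, 0 °C to rt, dark
Reagents that add atoms: N-iodosuccinimide, O=C1CCC(=O)N1I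
Why: Electrophilic aromatic iodination with acid-activated NIS should attack only the trialkoxy-activated ring, whose two free positions are equivalent by symmetry, and one equivalent of reagent plus the bulk of the first iodine should hold the reaction at the mono-iodide.

**Step 3**
Reactants: 3 1,2,3-tris(benzyloxy)-4-iodo-5-methylbenzene; 4 methyl 2,4-dihydroxy-3,6-dimethylbenzoate (atraric acid, 1.3 equiv); 5 carbon monoxide
Product: 7 methyl 2-hydroxy-3,6-dimethyl-4-{[2,3,4-tris(benzyloxy)-6-methylbenzoyl]oxy}benzoate, via aroylpalladium(II) iodide 6 (not isolated)
Conditions: CO (3 bar), Pd2(dba)3 (2.5 mol %), Xantphos (6 mol %), Et3N (3 equiv), toluene, 90 °C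
Reagents that add atoms: carbon monoxide (compound 5), [C-]#[O+]
Why: Pd(0) inserts into the C–I bond of 3, CO binds, and the electron-rich, di-ortho-substituted aryl group migrates onto it (helped by relief of steric strain), which forms the ring A C-1–C(=O) bond in aroylpalladium 6; exchange of iodide for the O-4 phenoxide of 4 and reductive elimination, favoured by the wide bite angle of Xantphos, then form the C(=O)–O bond and return Pd(0). The reaction type is the well-established palladium-catalysed three-component aryloxycarbonylation of aryl iodides with phenols (carbonylative C–O coupling). No ring is closed and no stereocentre is formed. The site selectivity needed is O-4 over O-2 of 4, and the substrate secures it: O-2–H sits in a six-membered hydrogen bond to the C-1 ester carbonyl and is flanked by C-1 and the C-3 methyl group, so only O-4–H is deprotonated by Et3N and binds to palladium. The chemoselectivity needed is CO insertion over direct C–O coupling, hydrodeiodination and C–H arylation of the neighbouring O-benzyl ring, and a CO atmosphere, an amine base free of carboxylate or carbonate, and a temperature below 100 °C should favour insertion. The step makes both bonds of the hindered ester carbonyl at once and avoids preparing and activating the crowded, decarboxylation-prone 2,3,4-trioxygenated 6-methylbenzoic acid.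

**Step 4**
Reactants: 7 methyl 2-hydroxy-3,6-dimethyl-4-{[2,3,4-tris(benzyloxy)-6-methylbenzoyl]oxy}benzoate
Product: 8 methyl 2-hydroxy-3,6-dimethyl-4-[(2,3,4-trihydroxy-6-methylbenzoyl)oxy]benzoate (target)
Conditions: H2 (1 atm), 10 % Pd/C, degassed EtOAc, rt; filtration and concentration under Ar
Reagents that add atoms: none
Why: Catalytic hydrogenolysis of benzyl aryl ethers runs under neutral conditions that leave the aryl ester, the methyl ester and the ring methyl groups untouched, and the non-nucleophilic solvent excludes transesterification.

**Compound list**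
1 | 5-methylpyrogallol (5-methylbenzene-1,2,3-triol) | Cc1cc(O)c(O)c(O)c1 | starting material
2 | 1,2,3-tris(benzyloxy)-5-methylbenzene | Cc1cc(OCc2ccccc2)c(OCc2ccccc2)c(OCc2ccccc2)c1 | intermediate
3 | 1,2,3-tris(benzyloxy)-4-iodo-5-methylbenzene | Cc1cc(OCc2ccccc2)c(OCc2ccccc2)c(OCc2ccccc2)c1I | intermediate
4 | methyl 2,4-dihydroxy-3,6-dimethylbenzoate (atraric acid) | COC(=O)c1c(C)cc(O)c(C)c1O | starting material
5 | carbon monoxide | [C-]#[O+] | starting material
6 | [2,3,4-tris(benzyloxy)-6-methylbenzoyl]palladium(II) iodide (Xantphos on palladium not drawn) | Cc1cc(OCc2ccccc2)c(OCc2ccccc2)c(OCc2ccccc2)c1C(=O)[Pd]I | intermediate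
7 | methyl 2-hydroxy-3,6-dimethyl-4-{[2,3,4-tris(benzyloxy)-6-methylbenzoyl]oxy}benzoate | COC(=O)c1c(C)cc(OC(=O)c2c(C)cc(OCc3ccccc3)c(OCc3ccccc3)c2OCc2ccccc2)c(C)c1O | intermediate
8 | methyl 2-hydroxy-3,6-dimethyl-4-[(2,3,4-trihydroxy-6-methylbenzoyl)oxy]benzoate | COC(=O)c1c(C)cc(OC(=O)c2c(C)cc(O)c(O)c2O)c(C)c1O | target

**Total step count:** 4. **Longest linear sequence:** 4 steps (1 → 2 → 3 → 7 → 8).

**Steps most likely to fail**

Step 3. Capture of the crowded aroylpalladium species by the phenoxide may be slow. Decarbonylation, hydrodeiodination or palladium attack on the neighbouring benzyl ring could then take over. The fallback sets out from 3 and replaces catalysis by polar chemistry. Iodine–magnesium exchange (iPrMgCl·LiCl, THF, 0 °C to rt) should give [2,3,4-tris(benzyloxy)-6-methylphenyl]magnesium chloride F1. Quenching with CO2 and acidifying should give 2,3,4-tris(benzyloxy)-6-methylbenzoic acid F2. Trifluoroacetic anhydride in toluene should turn F2 into 2,3,4-tris(benzyloxy)-6-methylbenzoic trifluoroacetic anhydride F3. F3 acylates O-4 of 4, and the route is rejoined at 7.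

Step 2. A second iodination at the remaining ring CH, or acid-induced loss of benzyl groups, may erode the mono-iodide. The fallback sets out from 2 and uses an electrophile that deactivates the ring after one substitution. Vilsmeier–Haack formylation (POCl3, DMF, 70 °C) should give N,N-dimethyl[2,3,4-tris(benzyloxy)-6-methylbenzylidene]iminium chloride F4. Aqueous NaOAc should hydrolyse F4 to 2,3,4-tris(benzyloxy)-6-methylbenzaldehyde F5. Pinnick oxidation (NaClO2, NaH2PO4, 2-methyl-2-butene, t-BuOH/H2O) should give the benzoic acid F2. F2 is joined to 4 through the mixed anhydride F3 as above, and the route is rejoined at 7.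

Step 4. Hydrogenolysis may stall through catalyst poisoning by traces of iodide or phosphine carried over from step 3, or through slow cleavage of the hindered 2-O-benzyl group. The liberated pyrogallol may also oxidise in air on the catalyst during filtration. The fallback sets out from 7 and replaces hydrogenolysis by Lewis-acid dealkylation with a cation scavenger (BCl3, pentamethylbenzene, CH2Cl2, −78 °C, methanol quench under Ar). These conditions should spare both esters and lead directly to 8.

**Further compounds**
F1 | step 3 | [2,3,4-tris(benzyloxy)-6-methylphenyl]magnesium chloride (LiCl not drawn) | Cc1cc(OCc2ccccc2)c(OCc2ccccc2)c(OCc2ccccc2)c1[Mg]Cl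
F2 | step 3 | 2,3,4-tris(benzyloxy)-6-methylbenzoic acid | Cc1cc(OCc2ccccc2)c(OCc2ccccc2)c(OCc2ccccc2)c1C(=O)O
F3 | step 3 | 2,3,4-tris(benzyloxy)-6-methylbenzoic trifluoroacetic anhydride | Cc1cc(OCc2ccccc2)c(OCc2ccccc2)c(OCc2ccccc2)c1C(=O)OC(=O)C(F)(F)F
F4 | step 2 | N,N-dimethyl[2,3,4-tris(benzyloxy)-6-methylbenzylidene]iminium chloride | C[N+](C)=Cc1c(C)cc(OCc2ccccc2)c(OCc2ccccc2)c1OCc1ccccc1.[Cl-]
F5 | step 2 | 2,3,4-tris(benzyloxy)-6-methylbenzaldehyde | Cc1cc(OCc2ccccc2)c(OCc2ccccc2)c(OCc2ccccc2)c1C=O
F0 | step 4 | none | none
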